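## Retrosynthetic overview

1. Cut the C3–O ester bond: the target comes from 3α,4α,7α,11-tetrahydroxyeudesman-8-one and (2S,3S)-epoxyangelic acid (angelic acid → allylic alcohol → Sharpless epoxidation → acid).
2. The 7α,11-diol comes from the 7(11)-en-8-one (nucleophilic epoxidation, then hydrolysis); the 3α,4α-diol comes from a Δ3-alkene (OsO4, α-face).
3. (5R,10R)-Eudesma-3,7(11)-dien-8-one comes from germacrone by a single proton-initiated transannular C5–C10 cation–olefin cyclisation, made enantioselective by a confined chiral Brønsted acid acting on the achiral, conformationally mobile ten-membered ring.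
4. Ring order: ten-membered germacrane ring (present in germacrone) → trans-decalin (C5–C10 bond) → spiro-oxirane at C7/C11 (opened again). The side-chain oxirane is made separately and joined last.

Assumption: germacrone (achiral, CAS 6902-91-6; sold by natural-product suppliers and crystallised from commercial zdravetz oil) counts as an inexpensive commercial starting material; in step 1 the catalyst antipode that gives the (5R,10R) series is used.

## Route

Step 1
Reactants: 1 germacrone, (3E,7E)-3,7-dimethyl-10-(propan-2-ylidene)cyclodeca-3,7-dien-1-one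
Product: 2 (5R,10R)-eudesma-3,7(11)-dien-8-one (trans-fused, 5α-H, 10β-CH3)
Conditions: chiral IDPi (imidodiphosphorimidate) Brønsted acid (5 mol %), (CF3)3COH/CHCl3, −40 °C
Reagents that add atoms: none
Why: Proposed new method: the confined chiral acid protonates C1 of the 1(10)-alkene in one of the two rapidly interconverting enantiomeric crossed conformers of achiral 1, the C10 cation is captured transannularly by C5 in a chair–chair array (anti addition across both E-alkenes, hence trans-fused 10β-CH3/5α-H) and the C4 cation loses H-3 to the catalyst anion to give the Δ3-alkene, so C5 and C10 are set by the catalyst antipode; the closest known reactions are the racemic acid-mediated transannular cyclisation of germacrone and germacrenes to eudesmanes and IDPi-catalysed enantioselective protonative polyene cyclisation.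

Step 2
Reactants: 2 (5R,10R)-eudesma-3,7(11)-dien-8-one
Product: 3 (3R,4S,5R,10R)-3α,4α-dihydroxyeudesm-7(11)-en-8-one (cuauhtemone)
Conditions: OsO4 (2 mol %), NMO (1.2 equiv), t-BuOH/THF/H2O, 0 °C → rt
Reagents that add atoms: osmium tetroxide O=[Os](=O)(=O)=O; N-methylmorpholine N-oxide C[N+]1([O-])CCOCC1; water O
Why: Upjohn cis-dihydroxylation attacks the electron-rich trisubstituted Δ3-alkene and not the tetrasubstituted enone, from the α-face anti to the axial C10 methyl (1,3-diaxial to C4), which sets C3 (R) and C4 (S) as the 3α,4α cis-diol.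

Step 3
Reactants: 3 cuauhtemone
Product: 4 (3R,4S,5R,7S,10R)-7α,11-epoxy-3α,4α-dihydroxyeudesman-8-one
Conditions: 30 % H2O2, NaOH (0.3 equiv), MeOH, 0 °C → rt
Reagents that add atoms: hydrogen peroxide OO
Why: Weitz–Scheffer nucleophilic epoxidation (as for pulegone) in which HOO− adds to C11 and the ring enolate closes onto oxygen along the chair-like axial trajectory at C7, i.e. on the α-face, which sets C7 (S) with the C7–O bond axial and C11 equatorial; the diol is inert.

Step 4
Reactants: 4 7α,11-epoxy-3α,4α-dihydroxyeudesman-8-one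
Product: 5 (3R,4S,5R,7S,10R)-3α,4α,7α,11-tetrahydroxyeudesman-8-one
Conditions: HClO4 (cat.), THF/H2O 3:1, rt
Reagents that add atoms: water O
Why: Acid-catalysed epoxide hydrolysis in which water opens the protonated oxirane at the tertiary C11 (C7, α to the carbonyl, does not ionise), so the C7–O bond and the 7α configuration are kept and C11 is not stereogenic.

Step 5
Reactants: 6 angelic acid, (Z)-2-methylbut-2-enoic acid
Product: 7 (Z)-2-methylbut-2-en-1-ol
Conditions: LiAlH4, Et2O, 0 °C → rt; aqueous work-up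
Reagents that add atoms: none
Why: LiAlH4 reduction of the carboxylic acid is a clean 1,2-reduction that leaves the trisubstituted alkene and its Z geometry untouched.

Step 6
Reactants: 7 (Z)-2-methylbut-2-en-1-ol
Product: 8 [(2R,3S)-2,3-dimethyloxiran-2-yl]methanol
Conditions: Ti(OiPr)4 (10 mol %), D-(−)-diethyl tartrate (12 mol %), t-BuOOH, 4 Å MS, CH2Cl2, −20 °C; non-aqueous work-up
Reagents that add atoms: tert-butyl hydroperoxide CC(C)(C)OO
Why: Sharpless asymmetric epoxidation in which the D-(−)-tartrate/Ti complex delivers oxygen to the alkene face opposite to that used by L-(+)-tartrate, setting both oxirane centres (2R,3S) with the Z relationship of CH2OH and C3-CH3 retained.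

Step 7
Reactants: 8 [(2R,3S)-2,3-dimethyloxiran-2-yl]methanol
Product: 9 (2S,3S)-2,3-dimethyloxirane-2-carboxylic acid, (2S,3S)-epoxyangelic acid
Conditions: RuCl3·xH2O (2 mol %), NaIO4 (3 equiv), CCl4/MeCN/H2O, rt
Reagents that add atoms: water O
Why: Sharpless RuO4 oxidation takes the primary alcohol through the aldehyde hydrate to the acid without touching the oxirane, and the C2 descriptor changes from R to S only because CO2H outranks C3 in the CIP order.

Step 8
Reactants: 9 (2S,3S)-epoxyangelic acid; 5 3α,4α,7α,11-tetrahydroxyeudesman-8-one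
Product: 11 (3R,4S,5R,7S,10R)-4α,7α,11-trihydroxy-8-oxoeudesman-3α-yl (2S,3S)-2,3-dimethyloxirane-2-carboxylate, via mixed Yamaguchi anhydride 10 (not isolated)
Conditions: 2,4,6-Cl3C6H2COCl, Et3N, THF, rt; then 5, DMAP, toluene, rt → 40 °C
Reagents that add atoms: none
Why: Yamaguchi esterification in which DMAP transfers the less hindered epoxyacyl group of the mixed anhydride to the only secondary hydroxyl (3α-OH; the 4-, 7- and 11-OH are tertiary), with no stereocentre touched and the oxirane and α-ketol stable to the mild base.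

## Compound list

1 | germacrone, (3E,7E)-3,7-dimethyl-10-(propan-2-ylidene)cyclodeca-3,7-dien-1-one | C/C1=C\CC(=C(C)C)C(=O)C/C(C)=C/CC1 | starting material
2 | (5R,10R)-eudesma-3,7(11)-dien-8-one | CC1=CCC[C@]2(C)CC(=O)C(=C(C)C)C[C@@H]12 | intermediate
3 | (3R,4S,5R,10R)-3α,4α-dihydroxyeudesm-7(11)-en-8-one (cuauhtemone) | O[C@@H]1CC[C@]2(C)CC(=O)C(=C(C)C)C[C@H]2[C@]1(C)O | intermediate
4 | (3R,4S,5R,7S,10R)-7α,11-epoxy-3α,4α-dihydroxyeudesman-8-one | O[C@@H]1CC[C@]2(C)CC(=O)[C@@](O3)(C3(C)C)C[C@H]2[C@]1(C)O | intermediate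
5 | (3R,4S,5R,7S,10R)-3α,4α,7α,11-tetrahydroxyeudesman-8-one | O[C@@H]1CC[C@]2(C)CC(=O)[C@@](O)(C(C)(C)O)C[C@H]2[C@]1(C)O | intermediate
6 | angelic acid, (Z)-2-methylbut-2-enoic acid | C/C=C(/C)C(=O)O | starting material
7 | (Z)-2-methylbut-2-en-1-ol | C/C=C(/C)CO | intermediate
8 | [(2R,3S)-2,3-dimethyloxiran-2-yl]methanol | C[C@@H]1O[C@]1(C)CO | intermediate
9 | (2S,3S)-2,3-dimethyloxirane-2-carboxylic acid | C[C@@H]1O[C@]1(C)C(=O)O | intermediate
10 | (2S,3S)-2,3-dimethyloxirane-2-carboxylic 2,4,6-trichlorobenzoic anhydride | C[C@@H]1O[C@]1(C)C(=O)OC(=O)c1c(Cl)cc(Cl)cc1Cl | intermediate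
11 | (3R,4S,5R,7S,10R)-4α,7α,11-trihydroxy-8-oxoeudesman-3α-yl (2S,3S)-2,3-dimethyloxirane-2-carboxylate | C[C@@H]1O[C@]1(C)C(=O)O[C@@H]1CC[C@]2(C)CC(=O)[C@@](O)(C(C)(C)O)C[C@H]2[C@]1(C)O | target

## Step count and risks

Total step count: 8. Longest linear sequence: 5 (steps 1–4 and 8; the side-chain branch is steps 5–7 and 8).

**Step 1.** Neither the enantioselectivity of the protonation nor the Δ3 regiochemistry of the proton loss (against Δ4 and Δ4(15)) has precedent on germacrone. The fallback sets out from 1 and comes back at 11. Cyclise 1 with an achiral acid (TsOH·H2O, CH2Cl2, 0 °C) to the racemate, that is 2 together with its enantiomer (5S,10S)-eudesma-3,7(11)-dien-8-one F1. Run steps 2–4 on the racemate, which gives beside 3, 4 and 5 the mirror-image diol ent-cuauhtemone F2, the ent-epoxide F3 and the ent-tetraol F4. Acylate the racemic tetraol with enantiopure 9 exactly as in step 8 (via 10), so that the two enantiomers become the diastereomers 11 and the (2S,3S)-epoxyangelate of the ent-tetraol F5, which are separated by chromatography or crystallisation. Absolute configuration then comes from 9 (classical resolution) and no longer from the catalyst.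

**Step 4.** Opening the α,β-epoxy ketone in acid can divert to acyl migration or to elimination, and it depends on the α-face selectivity of step 3. The fallback sets out from 3 and comes back at 5 without any epoxide. Deconjugative α-oxygenation (KOt-Bu in excess, O2, P(OEt)3, t-BuOH/THF, −20 °C) oxygenates the extended dienolate of 3 axially at C7 to 3α,4α-dihydroxy-7α-hydroperoxyeudesm-11(13)-en-8-one F6. The phosphite reduces this in the flask to 3α,4α,7α-trihydroxyeudesm-11(13)-en-8-one F7. Mukaiyama hydration of the isopropenyl group (Co(acac)2 cat., PhSiH3, O2, THF/i-PrOH, rt) then places the tertiary hydroxyl on C11 (Markovnikov, not stereogenic) and gives 5.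

**Step 8.** An α-quaternary epoxy acid has to be joined to an axial secondary alcohol next to a quaternary carbon, so the acylation may be slow or unselective. The fallback sets out from 5 (with commercial 6) and comes back at 11. Yamaguchi angeloylation (6, 2,4,6-trichlorobenzoyl chloride, Et3N, then 5, DMAP, toluene, 60 °C) proceeds via angelic 2,4,6-trichlorobenzoic anhydride F8. It gives with the flatter sp2 acid the ester 3α-angeloyloxy-4α,7α,11-trihydroxyeudesman-8-one F9. Its only C=C is then epoxidised with dimethyldioxirane (acetone, 0 °C) to 11 together with the (2R,3R)-epoxyangelate diastereomer F10, and the two are separated by HPLC.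

## Further compounds

F1 | step 1 | (5S,10S)-eudesma-3,7(11)-dien-8-one (ent-2) | CC1=CCC[C@@]2(C)CC(=O)C(=C(C)C)C[C@H]12
F2 | step 1 | (3S,4R,5S,10S)-3,4-dihydroxyeudesm-7(11)-en-8-one (ent-cuauhtemone) | O[C@H]1CC[C@@]2(C)CC(=O)C(=C(C)C)C[C@@H]2[C@@]1(C)O
F3 | step 1 | (3S,4R,5S,7R,10S)-7,11-epoxy-3,4-dihydroxyeudesman-8-one (ent-4) | O[C@H]1CC[C@@]2(C)CC(=O)[C@](O3)(C3(C)C)C[C@@H]2[C@@]1(C)O
F4 | step 1 | (3S,4R,5S,7R,10S)-3,4,7,11-tetrahydroxyeudesman-8-one (ent-5) | O[C@H]1CC[C@@]2(C)CC(=O)[C@](O)(C(C)(C)O)C[C@@H]2[C@@]1(C)O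
F5 | step 1 | (3S,4R,5S,7R,10S)-4,7,11-trihydroxy-8-oxoeudesman-3-yl (2S,3S)-2,3-dimethyloxirane-2-carboxylate | C[C@@H]1O[C@]1(C)C(=O)O[C@H]1CC[C@@]2(C)CC(=O)[C@](O)(C(C)(C)O)C[C@@H]2[C@@]1(C)O
F6 | step 4 | 3α,4α-dihydroxy-7α-hydroperoxyeudesm-11(13)-en-8-one | O[C@@H]1CC[C@]2(C)CC(=O)[C@@](OO)(C(C)=C)C[C@H]2[C@]1(C)O
F7 | step 4 | 3α,4α,7α-trihydroxyeudesm-11(13)-en-8-one | O[C@@H]1CC[C@]2(C)CC(=O)[C@@](O)(C(C)=C)C[C@H]2[C@]1(C)O
F8 | step 8 | (Z)-2-methylbut-2-enoic 2,4,6-trichlorobenzoic anhydride | C/C=C(/C)C(=O)OC(=O)c1c(Cl)cc(Cl)cc1Cl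
F9 | step 8 | 3α-angeloyloxy-4α,7α,11-trihydroxyeudesman-8-one | C/C=C(/C)C(=O)O[C@@H]1CC[C@]2(C)CC(=O)[C@@](O)(C(C)(C)O)C[C@H]2[C@]1(C)O
F10 | step 8 | (3R,4S,5R,7S,10R)-4,7,11-trihydroxy-8-oxoeudesman-3-yl (2R,3R)-2,3-dimethyloxirane-2-carboxylate | C[C@H]1O[C@@]1(C)C(=O)O[C@@H]1CC[C@]2(C)CC(=O)[C@@](O)(C(C)(C)O)C[C@H]2[C@]1(C)O
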